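**Retrosynthetic overview**
1. Target ⇒ keto diester 15: the C7–C11 bond and the C7 carbinol come last (α-isopropenylation of the C8 ketone, then oxygenation of the resulting dienolate).
2. 15 ⇒ alkene ketone 11: β-face cis-acetoxy-hydroxylation of the Δ3 alkene sets C3 and C4; angeloylation follows.
3. 11 ⇒ enone ketal 7: dissolving-metal reduction sets the trans ring fusion (C5); the C3 oxygen is removed through the enol triflate.
4. 7 ⇒ hydrindenedione 4: one-carbon ring expansion of the cyclopentanone (1,2-shift of C10 from C8 to a new C9) creates ring B.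
5. 4 ⇒ 2-methylcyclopentane-1,3-dione + ethyl vinyl ketone: asymmetric annulation sets C10. Ring order: ring A and a five-membered precursor of ring B in step 1, six-membered ring B by expansion in step 3.

Assumption: eudesmane numbering (ring A = C1–C5/C10, ring B = C5–C10) is used for every bicyclic compound, also before the ring expansion (cyclopentanone carbonyl = C8); angelic acid and 2-bromopropene are taken as commercial starting materials.

Target stereochemistry planned for: 3S,4R,5R,7S,10R, i.e. 10β-Me, 5α-H, 4β-OAc/4α-Me, 3β-O-angelate, 7α-OH/7β-isopropenyl.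

**Step 1**
Reactants: 1 2-methylcyclopentane-1,3-dione; 2 pent-1-en-3-one
Product: 4 (7aS)-4,7a-dimethyl-2,3,7,7a-tetrahydro-1H-indene-1,5(6H)-dione, via triketone 3 (not isolated)
Conditions: 2 (1.3 equiv), H2O, 70 °C; concentrate; L-phenylalanine (1.0 equiv), (1S)-(+)-10-camphorsulfonic acid (0.5 equiv), MeCN, 80 °C; recrystallise
Reagents that add atoms: none
Why: Michael addition followed by the amino-acid-mediated Hajos–Parrish–Eder–Sauer–Wiechert aldol condensation desymmetrises the prochiral triketone, L-phenylalanine giving the (S) quaternary centre (future C10, 10β-methyl), with the ee upgraded by crystallisation.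

**Step 2**
Reactants: 4 (7aS)-4,7a-dimethyl-2,3,7,7a-tetrahydro-1H-indene-1,5(6H)-dione
Product: 5 (7aR)-4,7a-dimethyl-1-methylidene-1,2,3,6,7,7a-hexahydro-5H-inden-5-one
Conditions: Ph3PCH3Br (1.3 equiv), KOt-Bu (1.25 equiv), toluene, 0 °C → rt
Reagents that add atoms: methyltriphenylphosphonium bromide, C[P+](c1ccccc1)(c1ccccc1)c1ccccc1.[Br-]
Why: Wittig methylenation is chemoselective for the saturated cyclopentanone because the conjugated enone carbonyl is much less electrophilic; no stereocentre is touched.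

**Step 3**
Reactants: 5 (7aR)-4,7a-dimethyl-1-methylidene-1,2,3,6,7,7a-hexahydro-5H-inden-5-one
Product: 7 (4aR)-6,6-dimethoxy-1,4a-dimethyl-4,4a,5,6,7,8-hexahydronaphthalen-2(3H)-one, via iodane adduct 6 (not isolated)
Conditions: PhI(OH)OTs (1.1 equiv), anhydrous MeOH, 3 Å sieves, −20 °C → rt; then Et3N
Reagents that add atoms: methanol, CO
Why: Proposed new method: oxidative semipinacol ring expansion of a purely aliphatic methylenecyclopentane in which a fully substituted carbon must migrate; the trivalent-iodine reagent adds in the Markovnikov sense (iodine on the CH2, methanol on C8), and loss of iodobenzene triggers a 1,2-shift of the ring bond antiperiplanar to C–I, which should be C8–C10 because the bulky aryliodanyl group sits anti to the quaternary carbon and that carbon best stabilises the bridged cation; C10 migrates with retention and the methoxy-oxocarbenium ion is trapped by methanol, so the C8 ketone is delivered already protected; closest known reactions are the Wittig/ring-expansion sequence with Koser's reagent on benzo-fused methylenecycloalkanes (aryl migration) and Tl(NO3)3 ring expansions of methylenecycloalkanes.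

**Step 4**
Reactants: 7 (4aR)-6,6-dimethoxy-1,4a-dimethyl-4,4a,5,6,7,8-hexahydronaphthalen-2(3H)-one
Product: 9 (4aR,8aR)-6,6-dimethoxy-1,4a-dimethyl-3,4,4a,5,6,7,8,8a-octahydronaphthalen-2-yl trifluoromethanesulfonate, via lithium enolate 8 (not isolated)
Conditions: Li (2.3 equiv), NH3(l)–THF, t-BuOH (1.0 equiv), −78 °C; isoprene; NH3 off; PhNTf2 (1.3 equiv), THF, 0 °C → rt
Reagents that add atoms: N-phenylbis(trifluoromethanesulfonimide), O=S(=O)(N(c1ccccc1)S(=O)(=O)C(F)(F)F)C(F)(F)F
Why: Birch-type dissolving-metal reduction protonates C5 axially from the α face to give the trans-decalin (5α-H anti to the 10β-methyl), and the regiodefined Δ3 enolate is O-triflated before it can equilibrate.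

**Step 5**
Reactants: 9 (4aR,8aR)-6,6-dimethoxy-1,4a-dimethyl-3,4,4a,5,6,7,8,8a-octahydronaphthalen-2-yl trifluoromethanesulfonate
Product: 11 (4aR,8aR)-5,8a-dimethyl-3,4,4a,7,8,8a-hexahydronaphthalen-2(1H)-one, via ketal alkene 10 (not isolated)
Conditions: Pd(OAc)2 (5 mol %), PPh3 (10 mol %), HCO2H (2 equiv), n-Bu3N (3 equiv), DMF, 60 °C; then 1 M HCl, THF, rt
Reagents that add atoms: water, O
Why: Palladium-catalysed formate hydrogenolysis of the enol triflate (oxidative addition, formate exchange, decarboxylation, C–H reductive elimination) gives the Δ3 trisubstituted alkene without touching a stereocentre, and the dimethyl ketal is hydrolysed by the dilute acid.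

**Step 6**
Reactants: 11 (4aR,8aR)-5,8a-dimethyl-3,4,4a,7,8,8a-hexahydronaphthalen-2(1H)-one
Product: 13 (1R,2S,4aR,8aR)-2-hydroxy-1,4a-dimethyl-6-oxodecahydronaphthalen-1-yl acetate, via iodo acetate 12 (not isolated)
Conditions: I2 (1.05 equiv), AgOAc (2.2 equiv), AcOH, rt, dark; then H2O (1.5 equiv) in AcOH, 90 °C, 2 h
Reagents that add atoms: silver acetate, CC(=O)[O-].[Ag+]; water, O
Why: Woodward cis-hydroxylation: the iodonium ion forms on the less hindered α face, acetate opens it trans-diaxially at the tertiary C4 from the β face, the acetoxy group then displaces the 3α-iodide from the rear to give the β-face acetoxonium ion, and its hydrolysis leaves the ester on the axial tertiary C4 oxygen and frees the equatorial 3β-OH, so C3 and C4 are set on the face opposite to OsO4.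

**Step 7**
Reactants: 13 (1R,2S,4aR,8aR)-2-hydroxy-1,4a-dimethyl-6-oxodecahydronaphthalen-1-yl acetate; 14 angelic acid
Product: 15 (1R,2S,4aR,8aR)-1-acetoxy-1,4a-dimethyl-6-oxodecahydronaphthalen-2-yl (2Z)-2-methylbut-2-enoate
Conditions: 14 (3 equiv), 2,4,6-Cl3C6H2COCl (3 equiv), Et3N (3 equiv), toluene, rt; then 13, toluene, 80 °C, no DMAP
Reagents that add atoms: none
Why: Yamaguchi-type mixed-anhydride esterification without nucleophilic catalyst acylates the only free hydroxyl (secondary, equatorial) at the less hindered angeloyl carbonyl and keeps the (Z) geometry; no stereocentre changes.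

**Step 8**
Reactants: 15 (1R,2S,4aR,8aR)-1-acetoxy-1,4a-dimethyl-6-oxodecahydronaphthalen-2-yl (2Z)-2-methylbut-2-enoate; 16 2-bromopropene
Product: 19 (3S,4R,5R,7S,10R)-4-acetoxy-3-angeloyloxy-7-hydroxyeudesm-11-en-8-one, via lithium enolate 17 (not isolated), via lithium dienolate 18 (not isolated)
Conditions: LiN(SiMe3)2 (2.2 equiv), THF–toluene, −78 → 0 °C; Pd2(dba)3 (2.5 mol %), P(t-Bu)3 (6 mol %), 16 (1.3 equiv), rt; then −78 °C, 3-phenyl-2-(phenylsulfonyl)oxaziridine (1.5 equiv); NH4Cl (aq)
Reagents that add atoms: 3-phenyl-2-(phenylsulfonyl)oxaziridine, O=S(=O)(c1ccccc1)N1OC1c1ccccc1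
Why: Palladium-catalysed α-alkenylation of the kinetic Δ7 enolate (C7, not the neopentyl C9) forms the C7–C11 bond, the more acidic product is deprotonated in the flask to the extended dienolate, and Davis oxidation delivers oxygen to the α-carbon along the axial α trajectory anti to the 10β-methyl, giving 7α-OH with the isopropenyl group equatorial (β).

**Compound list**
1 | 2-methylcyclopentane-1,3-dione | CC1C(=O)CCC1=O | starting material
2 | pent-1-en-3-one (ethyl vinyl ketone) | CCC(=O)C=C | starting material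
3 | 2-methyl-2-(3-oxopentyl)cyclopentane-1,3-dione | CCC(=O)CCC1(C)C(=O)CCC1=O | intermediate
4 | (7aS)-4,7a-dimethyl-2,3,7,7a-tetrahydro-1H-indene-1,5(6H)-dione | O=C1CC[C@]2(C)C(=O)CCC2=C1C | intermediate
5 | (7aR)-4,7a-dimethyl-1-methylidene-1,2,3,6,7,7a-hexahydro-5H-inden-5-one | O=C1CC[C@]2(C)C(=C)CCC2=C1C | intermediate
6 | (7aS)-1-methoxy-4,7a-dimethyl-1-{[phenyl(tosyloxy)iodanyl]methyl}-1,2,3,6,7,7a-hexahydro-5H-inden-5-one (C1 configuration undefined) | O=C1CC[C@]2(C)C(OC)(CI(OS(=O)(=O)c3ccc(C)cc3)c3ccccc3)CCC2=C1C | intermediate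
7 | (4aR)-6,6-dimethoxy-1,4a-dimethyl-4,4a,5,6,7,8-hexahydronaphthalen-2(3H)-one (8,8-dimethoxy Δ4-3-ketone) | O=C1CC[C@]2(C)CC(OC)(OC)CCC2=C1C | intermediate
8 | lithium (4aR,8aR)-6,6-dimethoxy-1,4a-dimethyl-3,4,4a,5,6,7,8,8a-octahydronaphthalen-2-olate (trans-fused Δ3 enolate) | C1C[C@@H]2[C@](C)(CCC([O-])=C2C)CC1(OC)OC.[Li+] | intermediate
9 | (4aR,8aR)-6,6-dimethoxy-1,4a-dimethyl-3,4,4a,5,6,7,8,8a-octahydronaphthalen-2-yl trifluoromethanesulfonate | C1C[C@@H]2[C@](C)(CCC(OS(=O)(=O)C(F)(F)F)=C2C)CC1(OC)OC | intermediate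
10 | (4aR,8aR)-7,7-dimethoxy-4,8a-dimethyl-1,2,4a,5,6,7,8,8a-octahydronaphthalene | C1C[C@@H]2[C@](C)(CCC=C2C)CC1(OC)OC | intermediate
11 | (4aR,8aR)-5,8a-dimethyl-3,4,4a,7,8,8a-hexahydronaphthalen-2(1H)-one (trans-fused Δ3-alkene 8-ketone) | C1C[C@@H]2[C@](C)(CCC=C2C)CC1=O | intermediate
12 | (1R,2R,4aR,8aR)-2-iodo-1,4a-dimethyl-6-oxodecahydronaphthalen-1-yl acetate (3α-iodo-4β-acetoxy) | C1C[C@@H]2[C@](C)(CC[C@@H](I)[C@]2(C)OC(C)=O)CC1=O | intermediate
13 | (1R,2S,4aR,8aR)-2-hydroxy-1,4a-dimethyl-6-oxodecahydronaphthalen-1-yl acetate (3β-hydroxy-4β-acetoxy) | C1C[C@@H]2[C@](C)(CC[C@H](O)[C@]2(C)OC(C)=O)CC1=O | intermediate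
14 | angelic acid, (2Z)-2-methylbut-2-enoic acid | C/C=C(/C)C(=O)O | starting material
15 | (1R,2S,4aR,8aR)-1-acetoxy-1,4a-dimethyl-6-oxodecahydronaphthalen-2-yl (2Z)-2-methylbut-2-enoate | C1C[C@@H]2[C@](C)(CC[C@H](OC(=O)/C(C)=C\C)[C@]2(C)OC(C)=O)CC1=O | intermediate
16 | 2-bromopropene | C=C(C)Br | starting material
17 | lithium Δ7-enolate of 15 | [Li+].[O-]C1=CC[C@@H]2[C@](C)(CC[C@H](OC(=O)/C(C)=C\C)[C@]2(C)OC(C)=O)C1 | intermediate
18 | lithium dienolate of the 7-isopropenyl-8-ketone | [Li+].[O-]C1=C(C(C)=C)C[C@@H]2[C@](C)(CC[C@H](OC(=O)/C(C)=C\C)[C@]2(C)OC(C)=O)C1 | intermediate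
19 | (3S,4R,5R,7S,10R)-4-acetoxy-3-angeloyloxy-7-hydroxyeudesm-11-en-8-one (CNP0381775.1) | C=C(C)[C@@]1(O)C[C@@H]2[C@](C)(CC[C@H](OC(=O)/C(C)=C\C)[C@]2(C)OC(C)=O)CC1=O | target

**Step count and risks**

Total step count: 8. Longest linear sequence: 8 steps (1 → 19).

Steps most likely to fail:

Step 3 (the proposed new step). The other ring bond (C8–C7) may migrate, as it does in diazonium-type expansions of such ketones, which would give the regioisomeric ketal with the oxygen next to C10. Fallback with known chemistry, the β-oxido carbenoid homologation, for which migration of the more substituted α-carbon is documented. It sets out from 4: CH2Br2 and excess LiN(i-Pr)2 in THF at −78 °C (the enone is held as its lithium dienolate while LiCHBr2 adds to the cyclopentanone) give the dibromomethyl carbinol F1. LiN(i-Pr)2 (2 equiv) then n-BuLi (2 equiv), −78 → 0 °C, effect bromine–lithium exchange and the 1,2-shift of the quaternary carbon; acid work-up gives the ring-expanded enedione F2. HC(OMe)3, MeOH and catalytic pyridinium p-toluenesulfonate ketalise only the saturated C8 ketone, and the route is rejoined at 7 (steps 2 and 3 are bypassed).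

Step 6. The acetyl group may migrate to the secondary 3β-oxygen in hot acetic acid, or hydrolysis may give a mixture of monoacetates. The fallback no longer relies on the regiochemistry of acetoxonium hydrolysis and installs the esters one at a time in reverse order. It sets out from 13 as obtained, whatever its isomer ratio: K2CO3 in MeOH gives the 3β,4β-diol F3. The mixed anhydride of step 7 acylates only the secondary equatorial hydroxyl to give the hydroxy angelate F4. Ac2O with catalytic Me3SiOTf in CH2Cl2 at −20 °C acetylates the tertiary axial 4β-OH, rejoining the route at 15.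

Step 8. Risks are over-alkenylation, base damage to the two esters, oxidation at the γ or C9 position, and only moderate facial selectivity at C7. The fallback builds the C7–C11 bond by aldol chemistry and the carbinol from an epoxide. It sets out from 15: LiN(i-Pr)2 at −78 °C then acetone (ZnCl2) give the aldol F5. MsCl/Et3N then DBU give the isopropylidene enone F6. t-BuOOH/DBU nucleophilic epoxidation, with ring closure from the axial α face, gives the 7α,11-epoxy ketone F7. Me3SiOTf/2,6-lutidine then DBU open the epoxide eliminatively at C11 to the allylic silyl ether F8. HF·pyridine removes the silyl group and the route is rejoined at 19.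

**Further compounds**
F1 | step 3 | (7aS)-1-(dibromomethyl)-1-hydroxy-4,7a-dimethyl-1,2,3,6,7,7a-hexahydro-5H-inden-5-one (C1 configuration undefined) | O=C1CC[C@]2(C)C(O)(C(Br)Br)CCC2=C1C
F2 | step 3 | (4aR)-1,4a-dimethyl-4,4a,7,8-tetrahydronaphthalene-2,6(3H,5H)-dione | O=C1CC[C@]2(C)CC(=O)CCC2=C1C
F3 | step 6 | (3S,4R,5R,10R)-3β,4β-dihydroxy-4α,10β-dimethyl-trans-decal-8-one | C1C[C@@H]2[C@](C)(CC[C@H](O)[C@]2(C)O)CC1=O
F4 | step 6 | (3S,4R,5R,10R)-3β-angeloyloxy-4β-hydroxy-4α,10β-dimethyl-trans-decal-8-one | C1C[C@@H]2[C@](C)(CC[C@H](OC(=O)/C(C)=C\C)[C@]2(C)O)CC1=O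
F5 | step 8 | 7-(2-hydroxypropan-2-yl) derivative of 15 (C7 configuration undefined) | CC(C)(O)C1C[C@@H]2[C@](C)(CC[C@H](OC(=O)/C(C)=C\C)[C@]2(C)OC(C)=O)CC1=O
F6 | step 8 | 4β-acetoxy-3β-angeloyloxyeudesm-7(11)-en-8-one | CC(C)=C1C[C@@H]2[C@](C)(CC[C@H](OC(=O)/C(C)=C\C)[C@]2(C)OC(C)=O)CC1=O
F7 | step 8 | 4β-acetoxy-3β-angeloyloxy-7α,11-epoxyeudesman-8-one | CC1(C)O[C@@]12C[C@@H]3[C@](C)(CC[C@H](OC(=O)/C(C)=C\C)[C@]3(C)OC(C)=O)CC2=O
F8 | step 8 | 7-O-trimethylsilyl ether of 19 | C=C(C)[C@@]1(O[Si](C)(C)C)C[C@@H]2[C@](C)(CC[C@H](OC(=O)/C(C)=C\C)[C@]2(C)OC(C)=O)CC1=O
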